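5 questions stand here, and you can answer them with one frozen number. The candidate steps: J and X give D and E, E speeds that same step, and D goes to G, perhaps reversibly.

| flask | J | X | remark | time |
|---|---|---|---|---|
| delta | 0.50 mM | 0.65 mM | run made earlier |  |
| zeta | 1 mM | 0.65 mM | run made earlier |  |
| maple | 0.50 mM | 0.650 mM (fed, over 15 s) | all else is in the flask from the start; the feed brings no volume worth counting | 4.0 min |
| cedar | 0.50 mM (fed, over 2.5 min) | 0.650 mM | all else is in the flask from the start; the feed brings no volume worth counting | 4.0 min |
| oak | 0.50 mM | 0.650 mM (fed, over 2.5 min) | all else is in the flask from the start; the feed brings no volume worth counting | 4.0 min |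
| larch | 0.50 mM | 0.650 mM | everything together at the start | 4.0 min |

- delta (time / min: G / %, D / %): 0.200: 0.5, 0; 0.333: 0, 1.1; 0.500: 0.3, 0; 0.833: 0, 1.4; 1.33: 1.9, 21.6; 2.50: 8.1, 78.8
- zeta (time / s: G / %, D / %): 10.0: 0, 0.3; 15.0: 0, 0; 25.0: 0, 1.2

(readings scatter by 1 percentage point)

* which flask leads in amount of G, in percent of the J charged ("all alike" within 1.5 percentage points) (maple / cedar / oak / larch / all alike)
* how much G is there at the end, in percent of the J charged: maple
* how much G is there at the end, in percent of the J charged: cedar
* how much G is there at the end, in percent of the J charged: oak
* how much G is there at the end, in percent of the J charged: larch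

- the numbers in the tables scatter with a standard deviation of 1 percentage point
- candidate steps: J + X -> D + E; D <-> G; J + X + E -> D + 2 E

Delta's last row gives 9.32% for the share s, G divided by G plus D. The ratio G/D reads 0.0880 and then 0.103, a climb smaller than the scatter of the first reading. So I freeze s, a quasi-equilibrium, and write G = s × converted J.

From above: converted J cannot pass the charge, so with s frozen, G stays at or below s. From below, take the flasks with the long feeds. Growth of E runs with the product of J and X, and while little has reacted that product is the same in oak and cedar. In that stretch a steady feed delays the clock by 1.25 min, half of its length. Delta has larch's recipe, so I reckon cedar at 4.0 min matches delta at 2.75 min, later than delta's last row. That row reads 86.9% converted, so I put cedar and oak at 8.10% of G or a little above. Maple's delay is shorter, so it sits higher in the bracket. The bracket is 1.2 percentage points wide, narrower than the margin. The scatter of s, about 1 point, moves the flasks together. I commit to "all alike".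

The forecast named larch at 14% and put maple at 13.5%, both above this bracket, with cedar and oak at 9%, inside it: “Earlier conversion favours larch”.

The flasks give all alike: maple 9.92%, cedar 9.15%, oak 9.15%, larch 9.95%. Larch stands 0.63 points above the top of my bracket, less than the scatter of s.

    J + X → D + E (k = 0.0610 M⁻¹ s⁻¹)
    D ⇌ G (K = 0.113, k = 0.0400 s⁻¹)
    J + X + E → D + 2 E (k = 2.59 × 10⁵ M⁻² s⁻¹)

In cedar, D and G relax by their own step, both ways together, with a half-life of 1.76 s, shorter than the time. Now take cedar with 0.20 mM of J. At 4.00 min it still has 78.0% of its J, so s predicts 2.05% of G. The flask holds 2.10%.

(The numbers in the tables were generated by integration with constants of no real substance; the scatter is artificial.)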